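**Assumption:** the target, 3,4,7-tribromo-2-chloro-1H-indole, has no stereocentre, so there is no enantiomer to select; the C3 stereocentre of intermediates 5 and 6 forms racemic and is erased in step 2.

## Retrosynthetic overview

1. C3–Br: installed last by electrophilic bromination of the 2-chloroindole, whose only free pyrrole carbon is C3.
2. C2–Cl: from the lactam C=O of 4,7-dibromooxindole by chlorodehydration with POCl3.
3. Key disconnection C3–C3a (with N1–C2): the oxindole comes from 2,5-dibromoaniline and ethyl (methylsulfanyl)acetate. The aniline is polarity-inverted by N-chlorination, so that an azasulfonium ylide and a [2,3]-sigmatropic shift bond the nucleophilic ester α-carbon to the normally nucleophilic ortho carbon of the aniline. The sulfur handle is then cut off reductively.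
4. Ring order: the benzene ring is bought with both bromines in place; the five-membered ring is closed in step 1; the C2 and C3 halogens follow.

## Route

**Step 1**
Reactants: 1 2,5-dibromoaniline; 2 ethyl 2-(methylsulfanyl)acetate
Product: 6 racemic 4,7-dibromo-3-(methylsulfanyl)indolin-2-one, via N-chloro-2,5-dibromoaniline 3 (not isolated), via azasulfonium chloride 4 (not isolated), via amino ester 5 (not isolated)
Conditions: t-BuOCl (1.05 equiv), CH2Cl2, −65 °C, 15 min; then 2 (1.05 equiv), −65 °C, 1 h; then Et3N (1.1 equiv), −65 °C → rt; then 2 M aq HCl, Et2O, rt → 40 °C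
Reagents that add atoms: none
Why: Gassman oxindole synthesis: N-chlorination makes the aniline the electrophilic partner, the sulfide adds at nitrogen, and the ester-stabilised sulfonium ylide formed with Et3N undergoes a [2,3]-sigmatropic (Sommelet–Hauser) shift to C6, the only free ortho carbon, so the C3–C3a bond forms without relying on the poor nucleophilicity of the dibrominated ring; acid then lactamises the amino ester, and the new C3 stereocentre is racemic and removed in step 2.

**Step 2**
Reactants: 6 racemic 4,7-dibromo-3-(methylsulfanyl)indolin-2-one
Product: 7 4,7-dibromoindolin-2-one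
Conditions: Zn dust (5 equiv), AcOH, 60 °C
Reagents that add atoms: none
Why: Dissolving-metal reductive desulfurisation: electron transfer from Zn cleaves the benzylic, α-carbonyl C–S bond (the leaving group is the stabilised oxindole enolate, protonated by AcOH) under conditions that leave aryl C–Br bonds intact, which Raney Ni would not guarantee; the C3 stereocentre disappears.

**Step 3**
Reactants: 7 4,7-dibromoindolin-2-one
Product: 8 4,7-dibromo-2-chloro-1H-indole
Conditions: POCl3 (4 equiv), imidazole (1.2 equiv), 1,2-dichloroethane, 80 °C; aq NaHCO3 work-up
Reagents that add atoms: phosphoryl chloride (POCl3), O=P(Cl)(Cl)Cl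
Why: Chlorodehydration of the lactam (O-phosphorylation, chloride addition–elimination at C2, then tautomerisation of the 2-chloro-3H-indole to the aromatic 1H-indole); the two bromines deactivate the ring and the 4-bromine shields C3, which suppresses the self-condensation seen with the parent oxindole.

**Step 4**
Reactants: 8 4,7-dibromo-2-chloro-1H-indole
Product: 9 3,4,7-tribromo-2-chloro-1H-indole
Conditions: NBS (1.05 equiv), DMF, 0 °C → rt, dark
Reagents that add atoms: N-bromosuccinimide (NBS), O=C1CCC(=O)N1Br
Why: Electrophilic aromatic bromination: C3 is the only unsubstituted pyrrole position and the most nucleophilic carbon of the 2-chloroindole, while the benzenoid positions are deactivated by two bromines; no stereocentre is involved.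

## Compound list

1 | 2,5-dibromoaniline | Nc1cc(Br)ccc1Br | starting material
2 | ethyl 2-(methylsulfanyl)acetate | CCOC(=O)CSC | starting material
3 | N-chloro-2,5-dibromoaniline | ClNc1cc(Br)ccc1Br | intermediate (not isolated)
4 | (2,5-dibromoanilino)(2-ethoxy-2-oxoethyl)methylsulfonium chloride | CCOC(=O)C[S+](C)Nc1cc(Br)ccc1Br.[Cl-] | intermediate (not isolated)
5 | ethyl 2-(2-amino-3,6-dibromophenyl)-2-(methylsulfanyl)acetate, racemic | CCOC(=O)C(SC)c1c(Br)ccc(Br)c1N | intermediate (not isolated)
6 | 4,7-dibromo-3-(methylsulfanyl)indolin-2-one, racemic | CSC1C(=O)Nc2c(Br)ccc(Br)c21 | intermediate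
7 | 4,7-dibromoindolin-2-one | O=C1Cc2c(Br)ccc(Br)c2N1 | intermediate
8 | 4,7-dibromo-2-chloro-1H-indole | Clc1cc2c(Br)ccc(Br)c2[nH]1 | intermediate
9 | 3,4,7-tribromo-2-chloro-1H-indole | Clc1[nH]c2c(Br)ccc(Br)c2c1Br | target

## Step count and risks

Total step count: 4. Longest linear sequence: 4.

The three steps most likely to fail:

**Step 1.** N-chlorination of a hindered, deactivated aniline may be slow or divert to ring chlorination at C4, and the ylide must rearrange onto an ortho carbon flanked by bromine. The fallback makes the side chain the electrophile instead of the aniline. It sets out from 1, which is acylated with (methylsulfanyl)acetyl chloride (pyridine, CH2Cl2, 0 °C) to N-(2,5-dibromophenyl)-2-(methylsulfanyl)acetamide F1. This is chlorinated next to sulfur with NCS (CH2Cl2, rt) to racemic 2-chloro-N-(2,5-dibromophenyl)-2-(methylsulfanyl)acetamide F2. Ionisation with SnCl4 (1,2-dichloroethane, 60 °C) gives an acyl-substituted thionium ion, an α-carbonyl cation equivalent, which closes by intramolecular Friedel–Crafts alkylation at C6 through the minor amide rotamer. The fallback comes back to the route at 6.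

**Step 2.** The sulfide C–S bond may resist Zn/AcOH, and forcing the reduction could start to remove aryl bromine. The fallback activates sulfur by oxidation first. It sets out from 6, which NaIO4 (MeOH/H2O, 0 °C) converts into 4,7-dibromo-3-(methylsulfinyl)indolin-2-one F3 (diastereomer mixture). Its far weaker C–S bond is cleaved by aluminium amalgam (Al/Hg, THF/H2O, 0 °C), as for β-keto sulfoxides, at a temperature where aryl bromides are inert. The fallback comes back at 7.

**Step 3.** Chlorodehydration of an N–H oxindole can be low-yielding through oligomerisation, and 8 is acid- and air-sensitive, so it should be used promptly. The fallback traps C3 during the chlorination. It sets out from 7, which under Vilsmeier–Haack conditions (POCl3, DMF, 0 → 60 °C, then aq NaOAc) gives 4,7-dibromo-2-chloro-1H-indole-3-carbaldehyde F4. Pinnick oxidation (NaClO2, NaH2PO4, 2-methyl-2-butene, t-BuOH/H2O) gives 4,7-dibromo-2-chloro-1H-indole-3-carboxylic acid F5. Ipso-bromodecarboxylation with NBS (DMF, rt) then delivers the target directly, so the fallback comes back at 9 and bypasses 8 and step 4.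

## Further compounds

F1 | step 1 | N-(2,5-dibromophenyl)-2-(methylsulfanyl)acetamide | CSCC(=O)Nc1cc(Br)ccc1Br
F2 | step 1 | 2-chloro-N-(2,5-dibromophenyl)-2-(methylsulfanyl)acetamide, racemic | CSC(Cl)C(=O)Nc1cc(Br)ccc1Br
F3 | step 2 | 4,7-dibromo-3-(methylsulfinyl)indolin-2-one, diastereomer mixture | CS(=O)C1C(=O)Nc2c(Br)ccc(Br)c21
F4 | step 3 | 4,7-dibromo-2-chloro-1H-indole-3-carbaldehyde | O=Cc1c(Cl)[nH]c2c(Br)ccc(Br)c12
F5 | step 3 | 4,7-dibromo-2-chloro-1H-indole-3-carboxylic acid | OC(=O)c1c(Cl)[nH]c2c(Br)ccc(Br)c12
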